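We want the amount of target after 50 h in a flask of 0.050 M substrate, the limiting reagent by charge, and we want to know whether green or red raises it.

| flask | substrate | reagent in the second phase | remark | time | volume of the second phase over the first |
|---|---|---|---|---|---|
| zeta | 0.070 M | 1.1 equiv | run made earlier |  |  |
| theta | 0.11 M | 1.1 equiv | run made earlier |  |  |
| flask | 0.050 M | 1.10 equiv |  | 50 h | 0.25 |

| run | time / h | target / % |
|---|---|---|
| zeta | 3.00 | 3.0 |
| zeta | 5.00 | 5.8 |
| zeta | 8.00 | 10.6 |
| zeta | 15.0 | 18.1 |
| zeta | 25.0 | 24.2 |
| zeta | 40.0 | 27.4 |
| theta | 2.50 | 3.7 |
| theta | 8.00 | 14.4 |
| theta | 15.0 | 24.6 |
| theta | 20.0 | 28.4 |
| theta | 30.0 | 30.8 |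
| theta | 40.0 | 31.3 |

(each reading ± 0.5 percentage points)

- in the second phase: reagent in the second phase; everything else is in the first
- charges count per volume of the first phase; a concentration in a rate is the amount of a species over the volume of its own phase; every rate counts per litre of the first phase
- the analysis behind the earlier runs scatters by 0.5 percentage points, standard deviation
- the earlier runs hold the two phases in the same ratio of volumes as the flask asked about

- green: doubling the amount of reagent in the second phase, all else as stated
- red: doubling the transfer coefficient of the reagent in the second phase, all else as stated

1. amount of target at 50 h, in percent of the substrate charged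
2. the change that raises the amount of target at 50 h, in percent of the substrate charged most ("none" if none brings more than 2 percentage points) (green / red / none)
3. amount of target at 50 h, in percent of the substrate charged, after red

Both earlier runs rise and then flatten, the zeta run near 27.4% and the theta run near 31.3%, so we treat target as a step response and count time in half-rise times. A half-rise time is the time at which target reaches half its last level. Drawing straight lines between readings, the zeta run gets there at 10.9 h and the theta run at 8.86 h.

Our first guess is that this time goes inversely with concentration, which gives this flask 15.3 h. But that rule, applied from the zeta run, misses the theta run by 1.93 h, so we let the two runs set a power of concentration instead, 0.458. This gives the flask's half-rise time as 12.7 h, and 50 h then holds 3.93 of them.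

That count gives a stage, not a level. It lies between the zeta run's last count, 3.67, and the theta run's, 4.52, so we may compare last levels. A separate power of concentration, 0.294, set in the same way by those two last levels, gives 24.8%. One doubt remains: the theta run gained 0.5 percentage points in its last step, no more than one scatter, so these readings cannot show whether target holds or falls later.

The forecast says 25.5%, between 23.5% and 27%, a little above our level. It picks green and puts red at 22%, between 18.5% and 24.5%, holding that “slower supply relative to substrate favours target”.

The flask gives 24.1%; green adds 10 points, while red moves it by −0.12 points, to 23.9%.

    reagent in the reaction phase ⇌ reagent in the second phase, rate k1*([reagent in the reaction phase] - [reagent in the second phase]/K1) per volume of the first phase (partition coefficient = 0.610, kL = 1.40 × 10⁻⁵ /s)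
    substrate + reagent in the reaction phase → target (k = 1.00 × 10⁻⁴ /M/s)
    2 reagent in the reaction phase → homo dimer (k = 7.40 × 10⁻⁵ /M/s)
    target ⇌ isomer of the product (K = 6.20, k = 4.30 × 10⁻⁶ /s)

At 12.5 h this flask holds 12.4% of target, half of its level at 50 h, beside our half-rise time of 12.7 h. For the neighbour flask at 0.20 M substrate, same recipe, the power set by the half-rise times gives a half-rise time of 6.74 h. There 50 h holds 7.42 of them, more than this flask's 3.93, and that neighbour stands at 34.7% of target with 42.1% of its substrate left.

The runs were generated by integration on assumed constants, noise included.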